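## The problem

The target is an achiral naamidine-type alkaloid built from three parts: a fully substituted 1-methyl-2-aminoimidazole, two different benzyl groups on C4 and C5, and a 1-methylimidazole-2,5-dione (dehydrohydantoin) ring attached through its C4 to the exocyclic 2-amino nitrogen. There is no stereocentre, so every selectivity question is one of position. The 4-methoxybenzyl group must sit on C4, beside the unsubstituted N3, and the 3-hydroxy-4,5-dimethoxybenzyl group on C5, beside the N1-methyl group. A late N-methylation or a late benzylation of a preformed ring could not tell these sites apart reliably. The dehydrohydantoin is an acylamidine between two carbonyl groups: nucleophiles and aqueous base open it and its C=N bond can be reduced, so it should be attached last, after all hydrogenolytic and strongly acidic or basic operations. The free phenol and the electron-rich 2-aminoimidazole are also best unmasked late. The feature that opens the structure is the C4–C5 bond of the imidazole: C4 carries N3 and the 4-methoxybenzyl group, C5 carries N1 and the other benzyl group, so in the open chain the pair is an α-amino ketone, N–CH(CH2Ar)–C(=O)–CH2Ar'. That is the pattern left when an acyl anion adds to an acylimine, and both halves then come from arylacetaldehydes. The stereocentre created at the amino-bearing carbon needs no control, because it becomes sp2 when the imidazole aromatises.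

## Retrosynthesis

**Dione ring.** The bond between the exocyclic nitrogen and C4 of the dione ring of target 21 is cut first, giving the phenolic 2-aminoimidazole 16 and 1-methylparabanic acid 17. Assembling the dione ring atom by atom on the amine would cost three or four operations. The direct condensation is one step, provided 17 is activated as its silyl imidate 18 and the amine attacks the non-urea carbonyl carbon C4. The phenol is carried through the heating as its trimethylsilyl ether (19, then 20) and is freed on methanolic work-up. Placing this step last keeps the acylamidine away from hydrogen and strong acid.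

**Protecting groups.** Compound 16 is traced to 15, in which the phenol is a benzyl ether and the 2-amino group a benzyl carbamate. Both are benzylic C–O bonds, so one hydrogenolysis removes them together. The carbamate is not only a protecting group: it is the blocking group that decides the ring closure one step earlier.

**Imidazole ring.** In 15 the C2–N3 bond, the N1–C5 bond and the C4=C5 unsaturation are disconnected, leaving α-amino ketone hydrochloride 10 and the methylated, Cbz-blocked isothiourea 12. The amine nitrogen of 10 sits on the carbon bearing the 4-methoxybenzyl group and becomes N3. The methyl group must therefore arrive on the guanidine nitrogen that condenses with the ketone, so that it ends on N1 beside C5. Cyanamide followed by N-methylation, or an unprotected N-methylguanidine, would leave two nitrogens able to close. In guanidino ketone 13 only the NHMe nitrogen is free and nucleophilic, so closure to carbinolamine 14 and dehydration give 15 with the substituents in the required positions. Reagent 12 is one acylation away from the catalogue salt 11.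

**C4–C5 bond (key).** Amine 10 is the deprotected form of Boc-amino ketone 9. Cutting the bond between the carbonyl carbon and the nitrogen-bearing carbon of 9 gives arylacetaldehyde 4 as acyl-anion donor and N-Boc imine 8, stored as the bench-stable α-amido sulfone 7. This is preferred to the obvious neighbour, a benzyl organometallic added to an amino acid derivative, because it joins two aldehydes catalytically with no organometallic reagent. Which aldehyde becomes the sulfone fixes which carbon carries nitrogen. The forward reaction must favour cross-coupling over self-reaction of two enolisable partners.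

**Fragments.** Aldehyde 4 comes from enol ether 3 by hydrolysis, 3 from benzaldehyde 2 by Wittig methoxymethylenation, and 2 from commercial 3-hydroxy-4,5-dimethoxybenzaldehyde 1 by benzylation. Sulfone 7 is the three-component adduct of commercial 4-methoxyphenylacetaldehyde 5, tert-butyl carbamate 6 and sodium p-toluenesulfinate. All carbon atoms of the skeleton except the guanidine carbon and the dione ring thus come from 1 and 5.

## Roads not taken

**Alternative 1:** The cut lies inside the dione ring: both N–C(=O) bonds of its N-methyl group are opened, giving amidino ester A2 (ethyl 2-amino-2-iminoacetate attached to the 2-amino nitrogen of the imidazole, phenol as its tert-butyldimethylsilyl ether) and methyl isocyanate A3. In the forward step the terminal amidine nitrogen adds to A3 and the new methylurea N–H closes onto the ester, giving silyl ether A1, which fluoride would convert into 21.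
- Merits: the methyl position in the dione ring is fixed by construction. The closure runs under mild base, with no refluxing toluene and no choice among three carbonyl groups of a parabanic acid.
- Weak points: it does not address the substituted imidazole, which must still be built in full, for instance through 16. A2 then needs O-silylation and amidine formation from 16, so three or four operations replace one. A2 offers three nucleophilic nitrogens to A3 (terminal amidine N, inner amidine N, ring N3). A3 is a volatile, highly toxic reagent.
- Comparison: in control of the dione regiochemistry this road is better than the chosen plan. The chosen plan sets against it a single-step condensation of a type already used on 2-aminoimidazoles, and it keeps a related ring annulation as its fallback for step 10.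

**Alternative 2:** The cut is the C4–CH2 bond of the imidazole. Creatinine A7 supplies N1-methyl, the 2-amino group and an oxygen at C4. C5 is benzylated by aldol condensation with the protected benzaldehyde and reduction, the amino group is doubly Boc-protected, and the C4 oxygen is converted into imidazol-4-yl triflate A5. Negishi coupling of A5 with 4-methoxybenzylzinc chloride A6 under Pd(OAc)2 and SPhos then gives the bis-Boc, methoxymethyl-protected imidazole A4.
- Merits: the positions of N-methyl and the amino group are inherited from A7, so no ring closure has to be steered. No arylacetaldehyde is handled. The C4 substituent can be varied late.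
- Weak points: a triflate of a 2-amino-imidazol-4-one has no close analogue; O-sulfonylation must beat N-sulfonylation on an acylguanidine. The electron-rich five-membered triflate should add slowly to palladium and is prone to S–O cleavage. The benzylzinc reagent homocouples. Protecting-group traffic is heavy (methoxymethyl, two Boc groups), and the overall length is no shorter.
- Comparison: this road is cleaner on the N1/N3 question, which the chosen plan settles only through the Cbz-blocked closure of step 8. The chosen plan sets against it a key C–C bond formation of an established reaction class, no untested heteroaryl electrophile and no organometallic step.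

**Alternative 3:** The cut is the C5–CH2 bond at the carbinol oxidation level. The free base of 4-(4-methoxybenzyl)-1-methyl-1H-imidazol-2-amine A9 would add through C5 to aldehyde 2 on warming in a neutral medium, giving racemic carbinol A8. Reductive removal of the hydroxyl group and of the benzyl ether would then lead to 16.
- Merits: it is the shortest road. It uses 2 directly and saves the homologation steps. C5 is the only free ring carbon of A9. A9 itself is available by the classical condensation of an N-methylamino ketone with a one-carbon amidine source, which places the methyl group without ambiguity.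
- Weak points: the electron-rich benzaldehyde 2 is a weak electrophile and the addition is reversible. The exocyclic amino group and N3 of A9 compete with C5. A8 ionises readily to an azafulvenium ion that a second molecule of A9 can capture. The deoxygenation must be carried out on this labile carbinol.
- Comparison: this road is shorter by about three steps and cleaner in N-methyl placement than the chosen plan. The chosen plan sets against it that its C–C bond is made on an open chain, where no ring nitrogen competes, by a reaction of known type, and that no addition has to be stopped at the mono-adduct stage.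

Key step: step 5

Assumption: compounds 11 and 17 and the thiazolium precatalyst are treated as catalogue materials, and the acylamidine of the target is drawn as its 4-amino tautomer, the form the route delivers after tautomeric equilibration.

## Route

Step 1
Reactants: 1 3-hydroxy-4,5-dimethoxybenzaldehyde
Product: 2 3-benzyloxy-4,5-dimethoxybenzaldehyde
Conditions: BnBr, K2CO3, DMF, 60 °C
Reagents that add atoms: benzyl bromide, BrCc1ccccc1
Why: Williamson ether synthesis on the phenoxide; the aldehyde is inert to K2CO3, and the benzyl ether withstands the base of step 2, the aqueous and anhydrous acid of steps 3 and 6 and the amine base of step 5 until hydrogenolysis in step 9.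

Step 2
Reactants: 2 3-benzyloxy-4,5-dimethoxybenzaldehyde
Product: 3 1-benzyloxy-2,3-dimethoxy-5-(2-methoxyethenyl)benzene (E/Z mixture)
Conditions: Ph3P(CH2OMe)Cl, KOtBu, THF, 0 °C to rt
Reagents that add atoms: (methoxymethyl)triphenylphosphonium chloride, COC[P+](c1ccccc1)(c1ccccc1)c1ccccc1.[Cl-]
Why: Wittig methoxymethylenation of an aromatic aldehyde with the non-stabilised ylide; the enol ether should form as an E/Z mixture, which is immaterial because both isomers hydrolyse to the same aldehyde.

Step 3
Reactants: 3 1-benzyloxy-2,3-dimethoxy-5-(2-methoxyethenyl)benzene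
Product: 4 (3-benzyloxy-4,5-dimethoxyphenyl)acetaldehyde
Conditions: 2 M aq HCl, THF, 45 °C
Reagents that add atoms: water, O
Why: Acid-catalysed enol ether hydrolysis (C-protonation, hydration of the oxocarbenium ion, loss of methanol) completes the one-carbon homologation; aryl benzyl and methyl ethers are stable to dilute acid, and 4 is used promptly because arylacetaldehydes self-condense on storage.

Step 4
Reactants: 5 4-methoxyphenylacetaldehyde, 6 tert-butyl carbamate
Product: 7 tert-butyl N-[2-(4-methoxyphenyl)-1-(4-methylbenzenesulfonyl)ethyl]carbamate (racemic)
Conditions: TolSO2Na, HCO2H, MeOH/H2O (1:2), rt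
Reagents that add atoms: sodium p-toluenesulfinate, Cc1ccc(S(=O)[O-])cc1.[Na+]
Why: Three-component amidoalkylation (Mannich-type condensation): formic acid promotes condensation of aldehyde and carbamate, and the sulfinate traps the N-acyliminium ion as the α-amido sulfone, which should crystallise from the aqueous medium and pull the equilibrium over; the racemic centre is destroyed when the sulfinate is eliminated in step 5.

Step 5
Reactants: 4 (3-benzyloxy-4,5-dimethoxyphenyl)acetaldehyde, 7 tert-butyl N-[2-(4-methoxyphenyl)-1-(4-methylbenzenesulfonyl)ethyl]carbamate
Product: 9 tert-butyl N-[4-(3-benzyloxy-4,5-dimethoxyphenyl)-1-(4-methoxyphenyl)-3-oxobutan-2-yl]carbamate (racemic), via N-Boc imine 8 (not isolated)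
Conditions: 3-benzyl-5-(2-hydroxyethyl)-4-methylthiazolium chloride (20 mol %), Et3N (10 equiv), 4 (1.5 equiv), CH2Cl2, 35 °C
Reagents that add atoms: none
Why: Et3N eliminates p-toluenesulfinate from 7, releasing N-Boc imine 8 at a low stationary concentration, and also deprotonates the thiazolium salt to the carbene. The carbene adds to the formyl group of 4 and proton transfer gives the nucleophilic hydroxy-enamine, the acyl-anion equivalent, which attacks the imine carbon of 8; collapse of the adduct returns the carbene and leaves ketone 9 with the bond that becomes C4–C5 of the imidazole. The closest known reaction type is the thiazolium-catalysed cross aza-benzoin addition of aldehydes to acylimines generated in situ from α-amido sulfones. No ring is closed. One stereocentre, the carbon bearing NHBoc, is formed without control as the racemate, which is acceptable because it becomes sp2 in step 8. The step needs cross-coupling to prevail over self-acyloin and aldol reaction of 4 and over tautomerisation of 8 to its enecarbamate: the acylimine is a much better electrophile than an aldehyde, it is released slowly into an excess of the donor, and the self-acyloin of 4 forms reversibly under the carbene and so feeds back into the productive path. Which aldehyde is donor and which acceptor is fixed by which one was made into the sulfone, so nitrogen ends on the carbon bearing the 4-methoxybenzyl group.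

Step 6
Reactants: 9 tert-butyl N-[4-(3-benzyloxy-4,5-dimethoxyphenyl)-1-(4-methoxyphenyl)-3-oxobutan-2-yl]carbamate
Product: 10 3-amino-1-(3-benzyloxy-4,5-dimethoxyphenyl)-4-(4-methoxyphenyl)butan-2-one hydrochloride (racemic)
Conditions: 4 M HCl in 1,4-dioxane, rt
Reagents that add atoms: hydrogen chloride, Cl
Why: Acidolysis of the tert-butyl carbamate with loss of 2-methylpropene and CO2; the benzyl ether and the ketone are inert to anhydrous HCl, and isolation as the hydrochloride prevents the dihydropyrazine-forming self-condensation of a free α-amino ketone.

Step 7
Reactants: 11 N,S-dimethylisothiouronium iodide (methyl N-methylcarbamimidothioate hydroiodide)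
Product: 12 benzyl N-[(methylamino)(methylsulfanyl)methylidene]carbamate
Conditions: CbzCl (1.0 equiv), NaHCO3, CH2Cl2/H2O, 0 °C to rt
Reagents that add atoms: benzyl chloroformate, O=C(Cl)OCc1ccccc1
Why: Schotten–Baumann N-acylation of the isothiourea at its unsubstituted, less hindered nitrogen gives the conjugated N-acylisothiourea; one equivalent of chloroformate at 0 °C limits double acylation.

Step 8
Reactants: 10 3-amino-1-(3-benzyloxy-4,5-dimethoxyphenyl)-4-(4-methoxyphenyl)butan-2-one hydrochloride, 12 benzyl N-[(methylamino)(methylsulfanyl)methylidene]carbamate
Product: 15 benzyl N-[5-(3-benzyloxy-4,5-dimethoxybenzyl)-4-(4-methoxybenzyl)-1-methyl-1H-imidazol-2-yl]carbamate, via guanidino ketone 13 (not isolated), via cyclic carbinolamine 14 (not isolated)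
Conditions: HgCl2, Et3N, DMF, 0 °C to rt; filter; then AcOH, 60 °C
Reagents that add atoms: none
Why: Thiophile-promoted guanylation (HgCl2 removes methanethiolate from 12 to give an acylcarbodiimide, to which the amine freed from 10 adds), followed by the intramolecular guanidine–ketone condensation of the classical 2-aminoimidazole synthesis from α-amino ketones. In 13 only the NHMe nitrogen is free and nucleophilic, the third nitrogen being deactivated as the carbamate, so 5-exo-trig attack on the ketone gives 14 with methyl on the nitrogen bonded to the former carbonyl carbon (N1 beside C5). Dehydration towards C4–H in warm AcOH aromatises the ring and removes both stereocentres.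

Step 9
Reactants: 15 benzyl N-[5-(3-benzyloxy-4,5-dimethoxybenzyl)-4-(4-methoxybenzyl)-1-methyl-1H-imidazol-2-yl]carbamate
Product: 16 5-{[2-amino-4-(4-methoxybenzyl)-1-methyl-1H-imidazol-5-yl]methyl}-2,3-dimethoxyphenol
Conditions: H2 (1 atm), 10% Pd/C, MeOH, rt
Reagents that add atoms: none
Why: Catalytic hydrogenolysis cleaves the aryl benzyl ether and the benzyl carbamate in one operation, releasing toluene and CO2; the aryl methyl ethers, the benzylic C–C bonds and the aminoimidazole should not be reduced at one atmosphere and room temperature.

Step 10
Reactants: 16 5-{[2-amino-4-(4-methoxybenzyl)-1-methyl-1H-imidazol-5-yl]methyl}-2,3-dimethoxyphenol, 17 1-methylparabanic acid (1-methylimidazolidine-2,4,5-trione)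
Product: 21 4-{[5-(3-hydroxy-4,5-dimethoxybenzyl)-4-(4-methoxybenzyl)-1-methyl-1H-imidazol-2-yl]amino}-1-methyl-1H-imidazole-2,5-dione (CNP0321799.0), via silyl imidate 18 (not isolated), via aryl silyl ether 19 (not isolated), via silylated product 20 (not isolated)
Conditions: 17, BSA (3 equiv), MeCN, 80 °C; then 16, toluene, 110 °C; then MeOH, rt
Reagents that add atoms: none
Why: Silyl-mediated amidine-forming condensation (addition–elimination of an amine on a silyl imidate), the established way to attach this dione unit to 2-aminoimidazoles. BSA converts 17 into silyl imidate 18 and masks the phenol of 16 as ether 19; the exocyclic amino group attacks C4 of 18, the more electrophilic non-urea carbon beside the former N–H, and loss of trimethylsilanol gives 20. Methanol then cleaves the aryl silyl ether.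

## Compound list

1 | 3-hydroxy-4,5-dimethoxybenzaldehyde | COc1cc(C=O)cc(O)c1OC | starting material
2 | 3-benzyloxy-4,5-dimethoxybenzaldehyde | COc1cc(C=O)cc(OCc2ccccc2)c1OC | intermediate
3 | 1-benzyloxy-2,3-dimethoxy-5-(2-methoxyethenyl)benzene (E/Z mixture) | COC=Cc1cc(OCc2ccccc2)c(OC)c(OC)c1 | intermediate
4 | (3-benzyloxy-4,5-dimethoxyphenyl)acetaldehyde | O=CCc1cc(OCc2ccccc2)c(OC)c(OC)c1 | intermediate
5 | 4-methoxyphenylacetaldehyde | COc1ccc(CC=O)cc1 | starting material
6 | tert-butyl carbamate | CC(C)(C)OC(N)=O | starting material
7 | tert-butyl N-[2-(4-methoxyphenyl)-1-(4-methylbenzenesulfonyl)ethyl]carbamate (racemic) | CC(C)(C)OC(=O)NC(Cc1ccc(OC)cc1)S(=O)(=O)c1ccc(C)cc1 | intermediate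
8 | tert-butyl N-[2-(4-methoxyphenyl)ethylidene]carbamate (not isolated) | CC(C)(C)OC(=O)N=CCc1ccc(OC)cc1 | intermediate
9 | tert-butyl N-[4-(3-benzyloxy-4,5-dimethoxyphenyl)-1-(4-methoxyphenyl)-3-oxobutan-2-yl]carbamate (racemic) | CC(C)(C)OC(=O)NC(Cc1ccc(OC)cc1)C(=O)Cc1cc(OCc2ccccc2)c(OC)c(OC)c1 | intermediate
10 | 3-amino-1-(3-benzyloxy-4,5-dimethoxyphenyl)-4-(4-methoxyphenyl)butan-2-one hydrochloride (racemic) | NC(Cc1ccc(OC)cc1)C(=O)Cc1cc(OCc2ccccc2)c(OC)c(OC)c1.Cl | intermediate
11 | N,S-dimethylisothiouronium iodide | CNC(=N)SC.I | starting material
12 | benzyl N-[(methylamino)(methylsulfanyl)methylidene]carbamate | CNC(SC)=NC(=O)OCc1ccccc1 | intermediate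
13 | benzyl N-[{[4-(3-benzyloxy-4,5-dimethoxyphenyl)-1-(4-methoxyphenyl)-3-oxobutan-2-yl]amino}(methylamino)methylidene]carbamate (racemic, not isolated) | CNC(=NC(=O)OCc1ccccc1)NC(Cc1ccc(OC)cc1)C(=O)Cc1cc(OCc2ccccc2)c(OC)c(OC)c1 | intermediate
14 | benzyl N-[5-(3-benzyloxy-4,5-dimethoxybenzyl)-5-hydroxy-4-(4-methoxybenzyl)-1-methylimidazolidin-2-ylidene]carbamate (diastereomer mixture, racemic, not isolated) | CN1C(=NC(=O)OCc2ccccc2)NC(Cc2ccc(OC)cc2)C1(O)Cc1cc(OCc2ccccc2)c(OC)c(OC)c1 | intermediate
15 | benzyl N-[5-(3-benzyloxy-4,5-dimethoxybenzyl)-4-(4-methoxybenzyl)-1-methyl-1H-imidazol-2-yl]carbamate | Cn1c(NC(=O)OCc2ccccc2)nc(Cc2ccc(OC)cc2)c1Cc1cc(OCc2ccccc2)c(OC)c(OC)c1 | intermediate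
16 | 5-{[2-amino-4-(4-methoxybenzyl)-1-methyl-1H-imidazol-5-yl]methyl}-2,3-dimethoxyphenol | Cn1c(N)nc(Cc2ccc(OC)cc2)c1Cc1cc(O)c(OC)c(OC)c1 | intermediate
17 | 1-methylparabanic acid (1-methylimidazolidine-2,4,5-trione) | CN1C(=O)NC(=O)C1=O | starting material
18 | 1-methyl-4-(trimethylsilyloxy)-1H-imidazole-2,5-dione (not isolated) | CN1C(=O)N=C(O[Si](C)(C)C)C1=O | intermediate
19 | 5-[3,4-dimethoxy-5-(trimethylsilyloxy)benzyl]-4-(4-methoxybenzyl)-1-methyl-1H-imidazol-2-amine (not isolated) | Cn1c(N)nc(Cc2ccc(OC)cc2)c1Cc1cc(O[Si](C)(C)C)c(OC)c(OC)c1 | intermediate
20 | O-trimethylsilyl ether of 21 (not isolated) | COc1ccc(Cc2nc(NC3=NC(=O)N(C)C3=O)n(C)c2Cc2cc(O[Si](C)(C)C)c(OC)c(OC)c2)cc1 | intermediate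
21 | 4-{[5-(3-hydroxy-4,5-dimethoxybenzyl)-4-(4-methoxybenzyl)-1-methyl-1H-imidazol-2-yl]amino}-1-methyl-1H-imidazole-2,5-dione (CNP0321799.0) | COc1ccc(Cc2nc(NC3=NC(=O)N(C)C3=O)n(C)c2Cc2cc(O)c(OC)c(OC)c2)cc1 | target

## Step count and risks

Total step count: 10. Longest linear sequence: 8 steps (steps 1, 2, 3, 5, 6, 8, 9 and 10, from 1 to 21); steps 4 and 7 are one-step side branches.

**Step 5 (key step).** The most likely failure is base-mediated tautomerisation of the enolisable acylimine to its aryl-conjugated enecarbamate before the acyl-anion equivalent captures it. Aldol self-condensation of the donor aldehyde and enolisation of the doubly activated benzylic ketone product under the large excess of amine add to this. The fallback replaces the umpolung by an acyl substitution; it sets out from 2 and returns at 9. Aldehyde 2 would be reduced with NaBH4 to (3-benzyloxy-4,5-dimethoxyphenyl)methanol F1, converted with SOCl2 into 1-benzyloxy-5-(chloromethyl)-2,3-dimethoxybenzene F2, and this into (3-benzyloxy-4,5-dimethoxybenzyl)magnesium chloride F3 with magnesium turnings in THF. F3 would be added at low temperature to tert-butyl N-[(2S)-1-[methoxy(methyl)amino]-3-(4-methoxyphenyl)-1-oxopropan-2-yl]carbamate F4, the Weinreb amide prepared from commercial N-Boc-O-methyl-L-tyrosine, N,O-dimethylhydroxylamine hydrochloride and carbonyldiimidazole, after its carbamate N–H has been deprotonated with i-PrMgCl. The chelated adduct should stop at the ketone stage and give tert-butyl N-[(2S)-4-(3-benzyloxy-4,5-dimethoxyphenyl)-1-(4-methoxyphenyl)-3-oxobutan-2-yl]carbamate F5, the (S)-enantiomer of 9. F5 takes the place of racemic 9 from step 6 on, since its configuration is erased in step 8.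

**Step 8.** Three things may go wrong: self-condensation of the liberated α-amino ketone before guanylation; ring closure through the carbamate-bearing nitrogen, or after premature loss of the blocking group, which would misplace the methyl group; and incomplete dehydration of the carbinolamine. The fallback is a Marckwald sequence that sets out from 10 and returns at 16. Salt 10 would be treated with methyl isothiocyanate and Et3N in ethanol and the thiourea closed by warming with dilute acid to 5-(3-benzyloxy-4,5-dimethoxybenzyl)-4-(4-methoxybenzyl)-1-methyl-1,3-dihydro-2H-imidazole-2-thione F6. Here only the methyl-bearing nitrogen can reach the ketone, so no blocking group is needed. Oxidative desulfurisation with H2O2 in AcOH would give 5-(3-benzyloxy-4,5-dimethoxybenzyl)-4-(4-methoxybenzyl)-1-methyl-1H-imidazole F7. C2-lithiation with n-BuLi at −78 °C and azide transfer from p-toluenesulfonyl azide would give 2-azido-5-(3-benzyloxy-4,5-dimethoxybenzyl)-4-(4-methoxybenzyl)-1-methyl-1H-imidazole F8. Hydrogenation over Pd/C then reduces the azide and removes the benzyl ether to give 16.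

**Step 10.** Possible failures are attack at the urea carbonyl or through the ring nitrogen instead of the exocyclic amine, sluggish conversion of a weakly nucleophilic amine, and hydrolytic opening of the acylamidine during work-up. The fallback builds the dione ring stepwise; it sets out from 16 and returns at 21. The phenol would be silylated with triisopropylsilyl chloride and imidazole to 5-[3,4-dimethoxy-5-(triisopropylsilyloxy)benzyl]-4-(4-methoxybenzyl)-1-methyl-1H-imidazol-2-amine F9. The amino group would be condensed with ethyl 2-ethoxy-2-iminoacetate to ethyl 2-amino-2-({5-[3,4-dimethoxy-5-(triisopropylsilyloxy)benzyl]-4-(4-methoxybenzyl)-1-methyl-1H-imidazol-2-yl}imino)acetate F10. Treatment with methyl isocyanate and Et3N would close the ring to the O-triisopropylsilyl ether of 21, F11, and Bu4NF would then release 21.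

**Step 9.** Traces of sulfur and mercury carried over from step 8, or the basic aminoimidazole itself, may poison the palladium surface and stall the reaction at a mono-deprotected stage. The fallback is a Lewis-acid debenzylation from 15 to 16: BCl3 with pentamethylbenzene as cation scavenger in CH2Cl2 at −78 to 0 °C should cleave both the aryl benzyl ether and the benzyl carbamate while leaving the aryl methyl ethers at that temperature. It creates no new intermediate.

**Step 3.** Acid-promoted aldol self-condensation and oligomerisation of the arylacetaldehyde during hydrolysis or isolation may erode the material. The fallback reaches 4 under non-protic conditions; it sets out from 2 and returns at 4. Corey–Chaykovsky epoxidation of 2 with trimethylsulfonium iodide and NaH in DMSO/THF would give 2-(3-benzyloxy-4,5-dimethoxyphenyl)oxirane F12. A catalytic amount of BF3·OEt2 in CH2Cl2 would then induce Meinwald rearrangement (benzylic C–O ionisation and hydride shift) to 4, which would be taken directly into step 5.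

## Further compounds

F1 | step 5 | (3-benzyloxy-4,5-dimethoxyphenyl)methanol | OCc1cc(OCc2ccccc2)c(OC)c(OC)c1
F2 | step 5 | 1-benzyloxy-5-(chloromethyl)-2,3-dimethoxybenzene | ClCc1cc(OCc2ccccc2)c(OC)c(OC)c1
F3 | step 5 | (3-benzyloxy-4,5-dimethoxybenzyl)magnesium chloride | Cl[Mg]Cc1cc(OCc2ccccc2)c(OC)c(OC)c1
F4 | step 5 | tert-butyl N-[(2S)-1-[methoxy(methyl)amino]-3-(4-methoxyphenyl)-1-oxopropan-2-yl]carbamate | CON(C)C(=O)[C@H](Cc1ccc(OC)cc1)NC(=O)OC(C)(C)C
F5 | step 5 | tert-butyl N-[(2S)-4-(3-benzyloxy-4,5-dimethoxyphenyl)-1-(4-methoxyphenyl)-3-oxobutan-2-yl]carbamate | CC(C)(C)OC(=O)N[C@@H](Cc1ccc(OC)cc1)C(=O)Cc1cc(OCc2ccccc2)c(OC)c(OC)c1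
F6 | step 8 | 5-(3-benzyloxy-4,5-dimethoxybenzyl)-4-(4-methoxybenzyl)-1-methyl-1,3-dihydro-2H-imidazole-2-thione | Cn1c(=S)[nH]c(Cc2ccc(OC)cc2)c1Cc1cc(OCc2ccccc2)c(OC)c(OC)c1
F7 | step 8 | 5-(3-benzyloxy-4,5-dimethoxybenzyl)-4-(4-methoxybenzyl)-1-methyl-1H-imidazole | Cn1cnc(Cc2ccc(OC)cc2)c1Cc1cc(OCc2ccccc2)c(OC)c(OC)c1
F8 | step 8 | 2-azido-5-(3-benzyloxy-4,5-dimethoxybenzyl)-4-(4-methoxybenzyl)-1-methyl-1H-imidazole | Cn1c(N=[N+]=[N-])nc(Cc2ccc(OC)cc2)c1Cc1cc(OCc2ccccc2)c(OC)c(OC)c1
F9 | step 10 | 5-[3,4-dimethoxy-5-(triisopropylsilyloxy)benzyl]-4-(4-methoxybenzyl)-1-methyl-1H-imidazol-2-amine | Cn1c(N)nc(Cc2ccc(OC)cc2)c1Cc1cc(O[Si](C(C)C)(C(C)C)C(C)C)c(OC)c(OC)c1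
F10 | step 10 | ethyl 2-amino-2-({5-[3,4-dimethoxy-5-(triisopropylsilyloxy)benzyl]-4-(4-methoxybenzyl)-1-methyl-1H-imidazol-2-yl}imino)acetate | CCOC(=O)C(=N)Nc1nc(Cc2ccc(OC)cc2)c(Cc2cc(O[Si](C(C)C)(C(C)C)C(C)C)c(OC)c(OC)c2)n1C
F11 | step 10 | O-triisopropylsilyl ether of 21 | COc1ccc(Cc2nc(NC3=NC(=O)N(C)C3=O)n(C)c2Cc2cc(O[Si](C(C)C)(C(C)C)C(C)C)c(OC)c(OC)c2)cc1
F0 | step 9 | none | none
F12 | step 3 | 2-(3-benzyloxy-4,5-dimethoxyphenyl)oxirane (racemic) | C1OC1c1cc(OCc2ccccc2)c(OC)c(OC)c1
A1 | alternative 1 | O-tert-butyldimethylsilyl ether of 21 | COc1ccc(Cc2nc(NC3=NC(=O)N(C)C3=O)n(C)c2Cc2cc(O[Si](C)(C)C(C)(C)C)c(OC)c(OC)c2)cc1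
A2 | alternative 1 | ethyl 2-amino-2-({5-[3-(tert-butyldimethylsilyloxy)-4,5-dimethoxybenzyl]-4-(4-methoxybenzyl)-1-methyl-1H-imidazol-2-yl}imino)acetate | CCOC(=O)C(=N)Nc1nc(Cc2ccc(OC)cc2)c(Cc2cc(O[Si](C)(C)C(C)(C)C)c(OC)c(OC)c2)n1C
A3 | alternative 1 | methyl isocyanate | CN=C=O
A4 | alternative 2 | 2-[bis(tert-butoxycarbonyl)amino]-5-[3-(methoxymethoxy)-4,5-dimethoxybenzyl]-4-(4-methoxybenzyl)-1-methylimidazole | Cn1c(N(C(=O)OC(C)(C)C)C(=O)OC(C)(C)C)nc(Cc2ccc(OC)cc2)c1Cc1cc(OCOC)c(OC)c(OC)c1
A5 | alternative 2 | 2-[bis(tert-butoxycarbonyl)amino]-5-[3-(methoxymethoxy)-4,5-dimethoxybenzyl]-1-methylimidazol-4-yl trifluoromethanesulfonate | Cn1c(N(C(=O)OC(C)(C)C)C(=O)OC(C)(C)C)nc(OS(=O)(=O)C(F)(F)F)c1Cc1cc(OCOC)c(OC)c(OC)c1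
A6 | alternative 2 | 4-methoxybenzylzinc chloride | COc1ccc(C[Zn]Cl)cc1
A7 | alternative 2 | creatinine | CN1CC(=O)N=C1N
A8 | alternative 3 | [2-amino-4-(4-methoxybenzyl)-1-methylimidazol-5-yl](3-benzyloxy-4,5-dimethoxyphenyl)methanol (racemic) | Cn1c(N)nc(Cc2ccc(OC)cc2)c1C(O)c1cc(OCc2ccccc2)c(OC)c(OC)c1
A9 | alternative 3 | 4-(4-methoxybenzyl)-1-methyl-1H-imidazol-2-amine | Cn1cc(Cc2ccc(OC)cc2)nc1N
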